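**Early pace.** The early readings of the ash run, which is this same flask followed so far, show target climbing at a pace that seems to ease, and I start from that easing.

| setting | ash | flask |
|---|---|---|
| starting material | 1.5 M | 1.5 M |
| reagent in the second phase | 1.2 M | 1.20 M |
| remark | the very flask that is asked about, followed so far |  |
| time |  | 20 h |
| volume of the second phase over the first |  | 0.50 |

ash run (percent of the starting material charged)

| time / h | target / % | starting material / % |
|---|---|---|
| 0.667 | 7.2 | 89.1 |
| 1.33 | 14.5 | 82.1 |
| 2.00 | 16.8 | 79.3 |
| 2.50 | 21.0 | 75.4 |

(readings scatter by 1 percentage point)

- in the second phase: reagent in the second phase; everything else is in the first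
- charges count per volume of the first phase; a concentration in a rate is the amount of a species over the volume of its own phase; every rate counts per litre of the first phase
- the earlier runs hold the two phases in the same ratio of volumes as the flask asked about

* amount of target at 20 h, in percent of the starting material charged
* the change that raises the amount of target at 20 h, in percent of the starting material charged most ("none" if none brings more than 2 percentage points) (Monday's / Tuesday's / none)
* amount of target at 20 h, in percent of the starting material charged, after Tuesday's

**Pace half-life.** In the ash run, up to 1.33 h target comes at 0.109 h⁻¹ of the charge, and from there to 2.50 h at 0.0556 h⁻¹, about half. Taken as a steady decline, this gives 1.29 h, my pace half-life, the time in which the pace of target halves. It is a reading, and loose under a scatter of 1 percentage point. I treat the last reading as the large part and what is still to come as the correction. Summing the fading pace gives a resting level of 28.4%, which is 7.4 points above that reading.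

**Time.** The asked 20 h is 15.5 pace half-lives, so by hand target rests at 28.4%, and that is my number.

**Transfer.** The first stretch of the ash run goes at 0.108 h⁻¹, about the same as 0.109 h⁻¹. No start-up lag shows in these readings, so by hand Monday's, doubling the transfer coefficient of the reagent in the second phase, gains nothing.

**Reagent amount.** By count the reagent in the second phase is the limiting reagent, with a charge of 80.0% of the starting material, but my resting level is lower than that. By hand, then, Tuesday's, doubling the amount of reagent in the second phase, gains nothing either, and my answer is none.

**Result.** The forecast gives 67%, Tuesday's as best and 93% after it, since “Doubling reagent removes the cap”. The flask gives 12.8%. Monday's moves target by −0.0053 points and Tuesday's by −0.7 points, to 12.1%, so the answer is none.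

    reagent in the reaction phase ⇌ reagent in the second phase, rate k1*([reagent in the reaction phase] - [reagent in the second phase]/K1) per volume of the first phase (partition coefficient = 0.340, kL = 8.80 h⁻¹)
    starting material + reagent in the reaction phase ⇌ target (K = 2.50 M⁻¹, k = 0.200 M⁻¹ h⁻¹)
    reagent in the reaction phase + target → over-reacted product (k = 0.320 M⁻¹ h⁻¹)
    2 reagent in the reaction phase → self-condensation product (k = 0.110 M⁻¹ h⁻¹)

**What ran.** In this flask, from 2.00 h to 20.0 h, reagent in the reaction phase falls from 0.481 M to 0.0641 M, while over-reacted product climbs from 4.71% to 19.8%. Target stands at 18.3% at 10.0 h, and this flask ends 16 points under the resting level from my pace half-life. For the neighbour flask read at 5.0 h, the pace half-life gives 26.5%, and the computed target is 20.9%.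

(The runs stem from a simulated flask with constants of no real substance, and the scatter is random.)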